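(The data are calculated for substances that don't exist; the scatter is artificial.)

You asked for a quick number, so I began with the late readings of the red run. From 8.00 min to 25.0 min, G crept from 29.6 % to 32.5 %, while E stayed between 2.2 % and 3.3 %.

in all of them: X 0.80 M
- red: the very flask that is asked about, followed so far
- flask: time 1.5 h

red run (percent of the X charged)

| time / min | E / % | G / % |
|---|---|---|
| 1.33 | 0.2 | 8.2 |
| 4.00 | 0.9 | 24.4 |
| 8.00 | 2.6 | 29.6 |
| 12.0 | 2.2 | 29.9 |
| 15.0 | 2.4 | 30.7 |
| 20.0 | 3.3 | 31.7 |
| 25.0 | 2.5 | 32.5 |

(readings scatter by 0.5 percentage points)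

- as a solid, counted per litre of solution: X
- steps thought possible: L <-> G; L <-> E; L <-> J; G <-> Q; X <-> L
- at the start none of X is in solution

- ratio of E to G at 30 s
- ratio of E to G at 1.5 h
- which of E and G there is more of at 1.5 h

E and G both leave L. If both steps are first order in L, L cancels from the ratio of their gains, so I took the reading at 4.00 min, before G stalled:

E / G = 0.9 % / 24.4 % = 0.0369

I took this as the branching ratio, a reading of E standing per G standing that stands in for the ratio of their gains from L, which some call a selectivity factor. With a scatter of 0.5 percentage points, it was a rough reading, and G may already have been passing on to Q by then, so it need not equal the ratio of the gains. At 25.0 min the readings gave: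

E / G = 2.5 % / 32.5 % = 0.0769

That was twice the branching ratio, so I reckoned 0.0369 for 30 s and something above 0.0769 for 1.5 h, with G ahead.

Your forecast gave 0.03 (0.01 to 0.06) and 0.08 (0.05 to 0.13), with G leading, and said “Early on, E/G is kinetic”. My early figure was higher than yours.

The flask gave 0.0400 at 30 s and 0.117 at 1.5 h, with G at 39.2 % and E at 4.57 %.

    L ⇌ G (K = 12.0, k = 0.139 min⁻¹)
    L ⇌ E (K = 9.50, k = 0.00540 min⁻¹)
    L ⇌ J (K = 1.50, k = 0.118 min⁻¹)
    G ⇌ Q (K = 1.20, k = 0.161 min⁻¹)
    X ⇌ L, rate k5*(cs5 - [L]) while solid is left; crystals form when [L] > cs5 (solubility = 0.670 M, k = 1.91 min⁻¹)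

The equilibrium constant of L into E over that of L into G was 0.792, more than the ratio reached at 1.5 h. That late ratio stood at 3.17 times the branching ratio.

For the neighbour charged with 1.4 M of X, I carried over the ratio read in the red run, since L had cancelled from the ratio of the gains, and so again reckoned 0.0369 for 30 s. The computed ratios were 0.0400 at 30 s and 0.116 at 1.5 h, the latter 3.14 times the branching ratio.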